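## The problem

Pestaphilone D (26) is a 7,8-dihydro-6H-isochromen-6-one: a pyran (O2, C1, C3, C4) is fused through C4a–C8a to a carbocycle, ring B (C4a, C5, C6 ketone, C7, C8, C8a), and the C1=C8a, C3=C4 and C4a=C5 double bonds form one vinylogous pyranone with the C6 ketone; a branched chain C9–C15 hangs from C3. The six stereocentres fall into three isolated groups: the trans diol C7 (tertiary, S)/C8 (secondary, R) in ring B, the trisubstituted epoxide C9 (R)/C10 (S), and the anti methyl/hydroxyl pair C13 (R)/C14 (S) beyond the (E)-C11=C12 alkene. Within a group one centre can steer its neighbour (C14 steers C13; the C7/C8 relation can be fixed by a cyclic transition state), but the groups are too far apart to steer each other, so each needs its own source of absolute configuration and the epoxide must be reagent controlled. The C9–C10 epoxide is tertiary at C9 and allylic at C10 (next to C11=C12), with C9 bonded to the C3 enol ether carbon, so it will not survive Brønsted or Lewis acids. The C8 hydroxyl is β to the C6 ketone (retro-aldol), and in any precursor with an sp3 C8a that carries a carbonyl group it is a β-leaving group; the pyranone itself is opened by amines and hard nucleophiles. The epoxide therefore has to arrive late in a preformed fragment, and the last deprotection has to be a fluoride-only operation. The feature that opens the synthesis is that C7 and C4a are 1,4-related across ring B and C7 bears oxygen: an oxygen bridge from C7 to C4a turns ring B into a 7-oxanorbornene, the product of a furan Diels–Alder reaction, and β-elimination from the C6 carbonyl later cuts the bridge at C4a, giving the C4a=C5 enone and the C7 hydroxyl.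

## Retrosynthesis

**Pyran (O2–C3 and C3–C4).** Removing the three triethylsilyl groups of 26 leads to 25. Cutting O2–C3 and C3–C4 gives the ring B unit 13, with C1 as a hydroxymethylene group and C4 as a methyl group on C4a, and the glycidic ester 23, whose ester carbon is C3. In the forward direction the dianion of 13 is acylated at C4 by 23 to give 24, which loses water to 25. The neighbouring cut C3–C9 would need an epoxide carbanion or a late epoxidation of a polyene, and cutting C4–C4a leads to an alkyne annulation (Alternative 2). The chosen cut divides the molecule into a ten-carbon piece with two stereocentres and a chain piece with four, and puts the epoxide into a fragment made by reagent control. It asks for C-selective reaction at C4 and for no acid after the coupling.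

**Ring B functional groups and the bridge.** 13 comes from the tris(silyl) ether 12 by oxidation of the primary silyl ether at C1, and 12 from the triol enone 11. Reconnecting the C7 oxygen to C4a (reverse of β-elimination, through the bridged ketone 10) and masking the C6 ketone as a silyl enol ether leads to the 7-oxanorbornene diol 9. C1 is deliberately at the alcohol level and the C8 oxygen is unacylated in 9: the carbonyl at C1 and the acyloxy group at C8 are removed before the bridge is opened, so the C8a–H/C8–O elimination that a β-acyloxy carbonyl compound would suffer has no chance.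

**Ring B skeleton (C7–C8 and C4a–C8a), the key cut.** 9 is the reduction product of the cycloadduct 8, and 8 is cut at C7–C8 and C4a–C8a into the silyloxyfuran 2 and the (Z)-acetoxyacryloyl imide 7. Other single cuts of ring B (C8–C8a, Alternative 1; C6–C7, Alternative 3) give open-chain precursors that need their own multistep enantioselective synthesis. This cut gives two achiral components that between them hold every carbon of ring B plus C1 and C4, both oxygens of the diol and the C6 oxygen. The forward reaction must join the methyl-bearing furan carbon to the acetoxy-bearing alkene carbon, place the acetoxy group anti to the bridge, and select one enantioface.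

**The two cycloaddition partners.** 2 is the silyl enol ether of the commercial furanone 1. 7 is cut at the enol C–O bond (anti addition of acetic acid to the alkyne of 6) and at the imide N–C bond (propiolic acid 3 and oxazolidin-2-one 4, joined through the mixed anhydride 5). Acetate is chosen as the C8 oxygen substituent because its (Z)-selective introduction uses acetic acid as the solvent and because it is removed reductively together with the imide.

**Side chain.** 23 comes from the epoxy alcohol 21 by oxidation (through the acid 22). 21 is the asymmetric epoxidation product of the dienol 20, which fixes C9 and C10 by reagent control. 20 is cut at C9=C10 and C11=C12 by two Wittig disconnections (dienoate 19, enal 18) back to the aldehyde 17, made from the ester 16 and the hydroxy ester 15. C13 is set from C14 by anti-selective methylation of ethyl (S)-3-hydroxybutanoate 14, which brings C14 from the chiral pool.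

## Roads not taken

Alternative 1: The cut is C8–C8a. In the forward step the open-chain keto aldehyde ester A2 is deprotonated at C8a to a glutaconate-type enolate, which adds to the C8 aldehyde and closes ring B as the aldol A1. Its merits are that a base is the only reagent, that C7 could come from a chiral-pool 2-hydroxy-2-methyl acid, and that A1 carries C1 and C4 just as the cycloadduct 8 does. Its weak points lie at C8 and in the product. C8 has to be set by 1,2-induction from a quaternary C7 whose three substituents (silyloxy, methyl, acyl) differ little, so the trans diol is not assured. The aldol is reversible, and A1 is a β-hydroxy ester with an acidic C8a–H, the elimination-prone arrangement that the chosen route avoids. A2 is an α-quaternary β-keto aldehyde open to deformylation and needs a (Z)-enone. In certainty that the ring-forming reaction type works, this road is better than the chosen one. The chosen plan sets against it that the C7/C8 relation follows from suprafacial addition to a (Z)-alkene, not from weak acyclic induction, and that ring B arises in one step from two achiral pieces, whereas A2 needs its own enantioselective synthesis.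

Alternative 2: The cuts are C4–C4a and O2–C3 together. In the forward step the enol O–H and the vinylic C4a–H of the ring B hydroxymethylene dienone A4 add across the terminal alkyne A5 under anodic ruthenium catalysis ([RuCl2(p-cymene)]2, current as the oxidant), giving A3, which is identical with 25. Its merits are real: it is the most convergent endgame, it forms the pyran under nearly neutral conditions with no strong base near the C8 silyloxy group, and it needs no chemical oxidant. In these respects it is better than the dianion acylation used here. Its weak points are the regiochemistry of insertion of a terminal alkyne (C4 must bond to C4a and C3 to oxygen), the use of an enol of a cross-conjugated dienone as directing group, and the exposure of the propargylic epoxide and the trisubstituted alkene of A5 to a cationic divalent ruthenium centre and an anode. It also says nothing about how the C7/C8 diol of A4 is made, which is the problem the chosen key step solves. The chosen plan sets against the higher convergence that C4 arrives as a furan methyl group and that the C3–C4 bond is made by carbonyl chemistry with a non-enolisable ester.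

Alternative 3: The cut is C6–C7. In the forward step a chiral triazolium-derived carbene converts the C6 aldehyde of the keto aldehyde A7 into an acyl anion equivalent that adds to the C7 methyl ketone, giving the α-ketol A6 with the tertiary alcohol. Its merit is that enantioselective carbene-catalysed benzoin cyclisations to six-membered tertiary α-ketols are a known reaction class, so the precedent for its key step is stronger than for the chosen cycloaddition. Its weak points for this target are that A6 holds only the six ring B carbons: C1 and C4 are absent, C4a is a ketal, C5 and C8a are plain methylene groups and the C4a=C5 double bond is missing. After ketal removal, C8a would have to be formylated next to the C8 silyloxy group, and C4 added at C4a. The α-silyloxy stereocentre of A7 is also epimerisable under the basic carbene conditions and may oppose the catalyst. The chosen plan sets against the better precedent that its cycloadduct 8 already contains C1, C4, both diol oxygens and the masked C6 ketone, so that six operations lead from 8 to 25.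

Key step: step 4

Remark: 13 (and likewise 24, F5 and F10) is drawn as the (Z)-hydroxymethylene enol; it should equilibrate with the (E)-enol and the 4-formyl tautomer, all of which give the same dianion, so this geometry carries no stereochemical information.
Remark: lithium salts formed by deprotonating a numbered compound (enolates, lithiated 4) are treated as forms of that compound and are not numbered separately.

Step 1
Reactants: 1 2,5-dimethylfuran-3(2H)-one (racemic)
Product: 2 2,5-dimethyl-3-(triisopropylsilyloxy)furan
Conditions: iPr3SiOTf, Et3N, CH2Cl2, 0 °C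
Reagents that add atoms: triisopropylsilyl trifluoromethanesulfonate, CC(C)[Si](OS(=O)(=O)C(F)(F)F)(C(C)C)C(C)C
Why: Soft enolisation and O-silylation of the furanone is driven by aromatisation to the furan; the stereocentre of 1 is lost, so the racemate serves.

Step 2
Reactants: 3 propiolic acid; 4 oxazolidin-2-one
Product: 6 3-(prop-2-ynoyl)-1,3-oxazolidin-2-one, via mixed pivalic anhydride 5 (not isolated)
Conditions: 3, tBuCOCl, Et3N, THF, −78 to −20 °C; then 4/n-BuLi, THF, −78 °C
Reagents that add atoms: none
Why: N-Acylation of a lithiated oxazolidinone by a mixed pivalic anhydride is standard imide synthesis; the nitrogen anion should attack the unhindered propioloyl carbonyl at −78 °C, where conjugate addition to the ynoyl group is slow.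

Step 3
Reactants: 6 3-(prop-2-ynoyl)-1,3-oxazolidin-2-one
Product: 7 3-[(2Z)-3-acetoxyprop-2-enoyl]-1,3-oxazolidin-2-one
Conditions: Pd(OAc)2 (5 mol %), LiOAc, AcOH, 25–40 °C
Reagents that add atoms: acetic acid, CC(=O)O
Why: Trans-hydroacetoxylation of a 2-alkynoic acid derivative: divalent palladium activates the alkyne, acetate adds anti at the β-carbon and the vinyl–palladium bond is protonated with retention, so H and OAc end up trans and the (Z)-enol acetate should result.

Step 4
Reactants: 2 2,5-dimethyl-3-(triisopropylsilyloxy)furan; 7 3-[(2Z)-3-acetoxyprop-2-enoyl]-1,3-oxazolidin-2-one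
Product: 8 3-{[(1S,2S,3R,4S)-3-acetoxy-1,4-dimethyl-5-(triisopropylsilyloxy)-7-oxabicyclo[2.2.1]hept-5-en-2-yl]carbonyl}-1,3-oxazolidin-2-one (acyl and acetoxy groups both endo, anti to the oxygen bridge)
Conditions: Cu(SbF6)2·L (10 mol %; L = 2,2'-(propane-2,2-diyl)bis[(4S)-4-tert-butyl-4,5-dihydro-1,3-oxazole], from CuCl2 and AgSbF6), 4 Å MS, CH2Cl2, −78 to −40 °C
Reagents that add atoms: none
Why: Proposed new method: the divalent copper bis(oxazoline) complex chelates both imide carbonyls of 7 in the s-cis form and lowers its LUMO, so the electron-rich furan 2 should add across its 2- and 5-positions in an asynchronous [4+2] process (at the stepwise limit a Mukaiyama–Michael attack by the silyl enol ether carbon followed by closure of the copper enolate onto the oxocarbenium carbon); the closest known reaction types are the Cu(SbF6)2–bis(oxazoline)-catalysed Diels–Alder reaction of furan with N-acryloyl oxazolidinone and the cycloadditions of 3-silyloxyfurans with activated alkenes. Ring B closes as the six-membered carbocycle of a 7-oxabicyclo[2.2.1]heptene by suprafacial addition on both partners, the furan oxygen becoming the C7–O–C4a bridge. Regiochemistry comes from the silyloxy group, which makes the methyl-bearing furan C2 (future C7) the nucleophilic terminus that bonds to the acetoxy-bearing β-carbon (C8), leaving furan C5 (C4a) to bond to the α-carbon (C8a). C8 and C8a are cis to each other because the (Z)-geometry of 7 is conserved, and both are anti to the bridge because the chelated imide sits endo; this is the relation that becomes the trans C7/C8 diol. The absolute configuration of the bridgeheads C7 and C4a, and through the suprafacial addition that of C8 and C8a, is set by the tert-butyl groups of the (S,S)-ligand, which shield the α-Si face of the square-planar chelate so that the furan adds to the α-Re face, the sense expected from the acryloyl imide case. The step needs regio-, endo- and enantioface selectivity at once, secured by the silyloxy group, the (Z)-alkene and the ligand respectively. The bulky iPr3Si group is chosen to hold back silyl transfer to an open Michael adduct, and the low temperature to hold back cycloreversion.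

Step 5
Reactants: 8 the cycloadduct
Product: 9 (1S,2R,3S,4R)-3-(hydroxymethyl)-1,4-dimethyl-6-(triisopropylsilyloxy)-7-oxabicyclo[2.2.1]hept-5-en-2-ol
Conditions: LiBH4 (excess), MeOH (1 equiv), THF, 0 to 23 °C
Reagents that add atoms: none
Why: LiBH4 reduces N-acyl oxazolidinones to primary alcohols and in excess cleaves the acetate reductively; the silyl enol ether and the bridge are inert to hydride. Removing the C1 carbonyl and the C8 acyloxy group here takes away the C8a–H/C8–O elimination pathway before the bridge is opened.

Step 6
Reactants: 9 the bridged diol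
Product: 11 (4S,5R,6S)-5,6-dihydroxy-4-(hydroxymethyl)-3,6-dimethylcyclohex-2-en-1-one, via bridged ketone 10 (not isolated)
Conditions: Bu4NF, AcOH, THF, 0 °C; then DBU (0.2 equiv), 0 °C
Reagents that add atoms: none
Why: Fluoride cleaves the silyl enol ether to the C6 ketone 10, whose β-alkoxy group at the tertiary bridgehead C4a is expelled by strain-driven E1cB elimination, the known base-induced opening of 7-oxanorbornan-2-ones; this gives the C4a=C5 enone and the free C7 hydroxyl. Acetic acid buffering limits retro-aldol cleavage at the C8 β-hydroxy ketone.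

Step 7
Reactants: 11 the triol enone
Product: 12 (4S,5R,6S)-3,6-dimethyl-5,6-bis(triethylsilyloxy)-4-[(triethylsilyloxy)methyl]cyclohex-2-en-1-one
Conditions: Et3SiOTf (4 equiv), 2,6-lutidine, CH2Cl2, −78 to 0 °C
Reagents that add atoms: triethylsilyl trifluoromethanesulfonate, CC[Si](CC)(CC)OS(=O)(=O)C(F)(F)F
Why: A silyl triflate with a hindered pyridine base silylates primary, secondary and tertiary hydroxyls alike; triethylsilyl is chosen because all such ethers can be removed at the end by fluoride alone.

Step 8
Reactants: 12 the tris(triethylsilyl) ether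
Product: 13 (4Z,5R,6S)-4-(hydroxymethylidene)-3,6-dimethyl-5,6-bis(triethylsilyloxy)cyclohex-2-en-1-one
Conditions: (COCl)2, DMSO, CH2Cl2, −78 to −30 °C; then Et3N, −78 to 0 °C
Reagents that add atoms: none
Why: Under Swern conditions a primary triethylsilyl ether is cleaved and oxidised in one operation while secondary and tertiary ones stay; the resulting 4-formyl enone should tautomerise to the conjugated hydroxymethylene dienone, which removes the C8a stereocentre as planned.

Step 9
Reactants: 14 ethyl (S)-3-hydroxybutanoate
Product: 15 ethyl (2S,3S)-3-hydroxy-2-methylbutanoate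
Conditions: LiN(iPr)2 (2.2 equiv), THF, −78 to −20 °C; MeI, DMPU, −78 to 0 °C
Reagents that add atoms: iodomethane, CI
Why: Fráter–Seebach alkylation: the lithium-chelated dianion is methylated on the face opposite the C3 methyl group, which sets C13 anti to C14.

Step 10
Reactants: 15 ethyl (2S,3S)-3-hydroxy-2-methylbutanoate
Product: 16 ethyl (2S,3S)-2-methyl-3-(triethylsilyloxy)butanoate
Conditions: Et3SiCl, imidazole, CH2Cl2, 0 to 23 °C
Reagents that add atoms: chlorotriethylsilane, CC[Si](Cl)(CC)CC
Why: Standard silylation of a secondary alcohol; the same silyl group as on the core allows one final deprotection.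

Step 11
Reactants: 16 ethyl (2S,3S)-2-methyl-3-(triethylsilyloxy)butanoate
Product: 17 (2S,3S)-2-methyl-3-(triethylsilyloxy)butanal
Conditions: iBu2AlH (1.1 equiv), CH2Cl2, −78 °C; aq. potassium sodium tartrate
Reagents that add atoms: none
Why: Partial reduction of the ester at −78 °C stops at the aluminium hemiacetal; the aldehyde is used crude and cold to protect its α-stereocentre.

Step 12
Reactants: 17 (2S,3S)-2-methyl-3-(triethylsilyloxy)butanal
Product: 18 (2E,4R,5S)-2,4-dimethyl-5-(triethylsilyloxy)hex-2-enal
Conditions: Ph3P=C(CH3)CHO, toluene, 90 °C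
Reagents that add atoms: 2-(triphenyl-λ5-phosphanylidene)propanal, CC(C=O)=P(c1ccccc1)(c1ccccc1)c1ccccc1
Why: Wittig olefination with a formyl-stabilised ylide should give the (E)-trisubstituted enal, setting the C11=C12 geometry.

Step 13
Reactants: 18 (2E,4R,5S)-2,4-dimethyl-5-(triethylsilyloxy)hex-2-enal
Product: 19 ethyl (2E,4E,6R,7S)-2,4,6-trimethyl-7-(triethylsilyloxy)octa-2,4-dienoate
Conditions: Ph3P=C(CH3)CO2Et, toluene, 80 °C
Reagents that add atoms: ethyl 2-(triphenyl-λ5-phosphanylidene)propanoate, CCOC(=O)C(C)=P(c1ccccc1)(c1ccccc1)c1ccccc1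
Why: A second stabilised-ylide Wittig reaction gives the (E)-2-methyl enoate, the C9=C10 alkene that will be epoxidised.

Step 14
Reactants: 19 the dienoate
Product: 20 (2E,4E,6R,7S)-2,4,6-trimethyl-7-(triethylsilyloxy)octa-2,4-dien-1-ol
Conditions: iBu2AlH (2.5 equiv), CH2Cl2, −78 °C
Reagents that add atoms: none
Why: 1,2-Reduction of a conjugated ester to the allylic alcohol by an aluminium hydride is routine.

Step 15
Reactants: 20 the dienol
Product: 21 [(2S,3S)-2-methyl-3-[(2E,4R,5S)-4-methyl-5-(triethylsilyloxy)hex-2-en-2-yl]oxiran-2-yl]methanol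
Conditions: Ti(OiPr)4, L-(+)-diethyl tartrate, t-BuOOH, 4 Å MS, CH2Cl2, −20 °C
Reagents that add atoms: tert-butyl hydroperoxide, CC(C)(C)OO
Why: Sharpless asymmetric epoxidation: the titanium tartrate complex delivers oxygen only to the allylic C9=C10 alkene, and L-(+)-tartrate gives the (2S,3S)-epoxy alcohol from an (E)-2-methyl allylic alcohol, which is C9 (R) and C10 (S) of the target, under reagent control.

Step 16
Reactants: 21 the epoxy alcohol
Product: 23 methyl (2R,3S)-2-methyl-3-[(2E,4R,5S)-4-methyl-5-(triethylsilyloxy)hex-2-en-2-yl]oxirane-2-carboxylate, via epoxy acid 22 (not isolated)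
Conditions: TEMPO (cat.), PhI(OAc)2, MeCN/pH 7 buffer, 0 to 23 °C; then Me3SiCHN2, toluene/MeOH, 0 °C
Reagents that add atoms: water, O; (trimethylsilyl)diazomethane, C[Si](C)(C)C=[N+]=[N-]
Why: Oxoammonium oxidation takes the primary alcohol through the aldehyde hydrate to the acid, and immediate methylation avoids storing the acid-sensitive glycidic acid; C9 is quaternary and cannot epimerise.

Step 17
Reactants: 13 the hydroxymethylene dienone; 23 the glycidic ester
Product: 25 (7S,8R)-7-methyl-3-[(2R,3S)-2-methyl-3-[(2E,4R,5S)-4-methyl-5-(triethylsilyloxy)hex-2-en-2-yl]oxiran-2-yl]-7,8-bis(triethylsilyloxy)-7,8-dihydro-6H-isochromen-6-one, via open-chain keto enol 24 (not isolated)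
Conditions: 13, LiN(iPr)2 (3.3 equiv), THF, −78 °C; 23, −78 to −30 °C; AcOH; then PPTS (cat.), CH2Cl2, 0 °C
Reagents that add atoms: none
Why: Double deprotonation of the vinylogous acid 13 gives a dianion whose C4 carbon, the last site deprotonated and the common γ-terminus of both enolate arms, should attack the non-enolisable, α-oxygen-activated ester (Claisen-type acylation of a polycarbonyl dianion, as used for pyranone synthesis). On acidification the C1 enol oxygen adds to the new C3 ketone and water is lost to the fully conjugated pyran. No stereocentre is formed or touched.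

Step 18
Reactants: 25 the tris(triethylsilyl) ether
Product: 26 Pestaphilone D, (7S,8R)-7,8-dihydroxy-3-[(2R,3S)-3-[(2E,4R,5S)-5-hydroxy-4-methylhex-2-en-2-yl]-2-methyloxiran-2-yl]-7-methyl-7,8-dihydro-6H-isochromen-6-one
Conditions: HF·pyridine, pyridine, THF, 0 to 23 °C
Reagents that add atoms: none
Why: Buffered HF·pyridine cleaves triethylsilyl ethers, and the excess pyridine should keep the medium from opening the allylic, tertiary epoxide.

**Compound list**

1 | 2,5-dimethylfuran-3(2H)-one (racemic) | CC1OC(C)=CC1=O | starting material
2 | 2,5-dimethyl-3-(triisopropylsilyloxy)furan | Cc1oc(C)cc1O[Si](C(C)C)(C(C)C)C(C)C | intermediate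
3 | propiolic acid | C#CC(=O)O | starting material
4 | oxazolidin-2-one | O=C1NCCO1 | starting material
5 | prop-2-ynoic 2,2-dimethylpropanoic anhydride (not isolated) | C#CC(=O)OC(=O)C(C)(C)C | intermediate
6 | 3-(prop-2-ynoyl)-1,3-oxazolidin-2-one | C#CC(=O)N1CCOC1=O | intermediate
7 | 3-[(2Z)-3-acetoxyprop-2-enoyl]-1,3-oxazolidin-2-one | CC(=O)O/C=C\C(=O)N1CCOC1=O | intermediate
8 | 3-{[(1S,2S,3R,4S)-3-acetoxy-1,4-dimethyl-5-(triisopropylsilyloxy)-7-oxabicyclo[2.2.1]hept-5-en-2-yl]carbonyl}-1,3-oxazolidin-2-one | C[C@@]12O[C@@](C)(C=C1O[Si](C(C)C)(C(C)C)C(C)C)[C@@H](C(=O)N1CCOC1=O)[C@H]2OC(C)=O | intermediate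
9 | (1S,2R,3S,4R)-3-(hydroxymethyl)-1,4-dimethyl-6-(triisopropylsilyloxy)-7-oxabicyclo[2.2.1]hept-5-en-2-ol | C[C@@]12O[C@@](C)(C=C1O[Si](C(C)C)(C(C)C)C(C)C)[C@@H](CO)[C@H]2O | intermediate
10 | (1S,4S,5S,6R)-6-hydroxy-5-(hydroxymethyl)-1,4-dimethyl-7-oxabicyclo[2.2.1]heptan-2-one (not isolated) | C[C@@]12O[C@@](C)(CC1=O)[C@@H](CO)[C@H]2O | intermediate
11 | (4S,5R,6S)-5,6-dihydroxy-4-(hydroxymethyl)-3,6-dimethylcyclohex-2-en-1-one | CC1=CC(=O)[C@@](C)(O)[C@H](O)[C@@H]1CO | intermediate
12 | (4S,5R,6S)-3,6-dimethyl-5,6-bis(triethylsilyloxy)-4-[(triethylsilyloxy)methyl]cyclohex-2-en-1-one | CC1=CC(=O)[C@@](C)(O[Si](CC)(CC)CC)[C@H](O[Si](CC)(CC)CC)[C@@H]1CO[Si](CC)(CC)CC | intermediate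
13 | (4Z,5R,6S)-4-(hydroxymethylidene)-3,6-dimethyl-5,6-bis(triethylsilyloxy)cyclohex-2-en-1-one | CC1=CC(=O)[C@@](C)(O[Si](CC)(CC)CC)[C@H](O[Si](CC)(CC)CC)/C1=C\O | intermediate
14 | ethyl (S)-3-hydroxybutanoate | CCOC(=O)C[C@H](C)O | starting material
15 | ethyl (2S,3S)-3-hydroxy-2-methylbutanoate | CCOC(=O)[C@@H](C)[C@H](C)O | intermediate
16 | ethyl (2S,3S)-2-methyl-3-(triethylsilyloxy)butanoate | CCOC(=O)[C@@H](C)[C@H](C)O[Si](CC)(CC)CC | intermediate
17 | (2S,3S)-2-methyl-3-(triethylsilyloxy)butanal | O=C[C@@H](C)[C@H](C)O[Si](CC)(CC)CC | intermediate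
18 | (2E,4R,5S)-2,4-dimethyl-5-(triethylsilyloxy)hex-2-enal | C/C(=C\[C@@H](C)[C@H](C)O[Si](CC)(CC)CC)C=O | intermediate
19 | ethyl (2E,4E,6R,7S)-2,4,6-trimethyl-7-(triethylsilyloxy)octa-2,4-dienoate | C/C(=C\[C@@H](C)[C@H](C)O[Si](CC)(CC)CC)/C=C(\C)C(=O)OCC | intermediate
20 | (2E,4E,6R,7S)-2,4,6-trimethyl-7-(triethylsilyloxy)octa-2,4-dien-1-ol | C/C(=C\[C@@H](C)[C@H](C)O[Si](CC)(CC)CC)/C=C(\C)CO | intermediate
21 | [(2S,3S)-2-methyl-3-[(2E,4R,5S)-4-methyl-5-(triethylsilyloxy)hex-2-en-2-yl]oxiran-2-yl]methanol | C/C(=C\[C@@H](C)[C@H](C)O[Si](CC)(CC)CC)[C@@H]1O[C@@]1(C)CO | intermediate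
22 | (2R,3S)-2-methyl-3-[(2E,4R,5S)-4-methyl-5-(triethylsilyloxy)hex-2-en-2-yl]oxirane-2-carboxylic acid (not isolated) | C/C(=C\[C@@H](C)[C@H](C)O[Si](CC)(CC)CC)[C@@H]1O[C@@]1(C)C(=O)O | intermediate
23 | methyl (2R,3S)-2-methyl-3-[(2E,4R,5S)-4-methyl-5-(triethylsilyloxy)hex-2-en-2-yl]oxirane-2-carboxylate | C/C(=C\[C@@H](C)[C@H](C)O[Si](CC)(CC)CC)[C@@H]1O[C@@]1(C)C(=O)OC | intermediate
24 | (4Z,5R,6S)-4-(hydroxymethylidene)-6-methyl-3-{2-[(2R,3S)-2-methyl-3-[(2E,4R,5S)-4-methyl-5-(triethylsilyloxy)hex-2-en-2-yl]oxiran-2-yl]-2-oxoethyl}-5,6-bis(triethylsilyloxy)cyclohex-2-en-1-one (not isolated) | C/C(=C\[C@@H](C)[C@H](C)O[Si](CC)(CC)CC)[C@@H]1O[C@@]1(C)C(=O)CC1=CC(=O)[C@@](C)(O[Si](CC)(CC)CC)[C@H](O[Si](CC)(CC)CC)/C1=C\O | intermediate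
25 | (7S,8R)-7-methyl-3-[(2R,3S)-2-methyl-3-[(2E,4R,5S)-4-methyl-5-(triethylsilyloxy)hex-2-en-2-yl]oxiran-2-yl]-7,8-bis(triethylsilyloxy)-7,8-dihydro-6H-isochromen-6-one | C/C(=C\[C@@H](C)[C@H](C)O[Si](CC)(CC)CC)[C@@H]1O[C@@]1(C)C1=CC2=CC(=O)[C@@](C)(O[Si](CC)(CC)CC)[C@H](O[Si](CC)(CC)CC)C2=CO1 | intermediate
26 | Pestaphilone D, (7S,8R)-7,8-dihydroxy-3-[(2R,3S)-3-[(2E,4R,5S)-5-hydroxy-4-methylhex-2-en-2-yl]-2-methyloxiran-2-yl]-7-methyl-7,8-dihydro-6H-isochromen-6-one | C/C(=C\[C@@H](C)[C@H](C)O)[C@@H]1O[C@@]1(C)C1=CC2=CC(=O)[C@@](C)(O)[C@H](O)C2=CO1 | target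

**Step count and risk**

Total: 18 steps. Longest linear sequence: 10 steps (14 to 26, steps 9–18); the core branch from 3 runs 9 steps (steps 2–8, 17, 18).

Least certain steps:

1. Step 4 (key step). Several processes can defeat it:
   - silyl transfer, giving an open Michael adduct in place of ring closure;
   - twisting of the (Z)-acetoxyacryloyl unit out of the chelate plane, which would cost reactivity and facial discrimination;
   - exo approach, which would invert C8 relative to C7;
   - cycloreversion of an adduct with two quaternary bridgeheads.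

   Fallback (auxiliary control in place of catalyst control, with established reaction types): it sets out from 3 and 2 and returns to the route at 9. The anhydride 5 made from 3 acylates lithiated (R)-4-benzyloxazolidin-2-one to give (4R)-4-benzyl-3-(prop-2-ynoyl)-1,3-oxazolidin-2-one F1. The conditions of step 3 turn it into (4R)-3-[(2Z)-3-acetoxyprop-2-enoyl]-4-benzyl-1,3-oxazolidin-2-one F2. F2 and 2 are combined under Et2AlCl chelation, the standard activation of N-enoyl oxazolidinone auxiliaries in Diels–Alder reactions, or simply near room temperature, where 3-silyloxyfurans add to activated alkenes. The benzyl group shields the α-Si face, and the diastereomers are separated by chromatography to give the 4-benzyl analogue of 8, F3. LiBH4 as in step 5 removes auxiliary and acetate and gives 9.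

2. Step 17. The dianion may react at oxygen or at C5 in place of C4, the hindered ester may acylate too slowly at low temperature, and on warming the C8 silyloxy group may be lost by β-elimination from the C1 enolate arm.

   Fallback (aldol and oxidation in place of acylation): it sets out from 21 and 13 and returns at 24. 21 is oxidised (Dess–Martin periodinane, NaHCO3) to (2R,3S)-2-methyl-3-[(2E,4R,5S)-4-methyl-5-(triethylsilyloxy)hex-2-en-2-yl]oxirane-2-carbaldehyde F4. The dianion of 13 adds to F4 at −78 °C, where elimination is slow and the reversible aldol favours the conjugated C4 adduct, to give the C3 carbinol F5 (either C3 epimer serves). Dess–Martin oxidation of F5 gives 24, which closes to 25 as in step 17.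

3. Step 3. The (Z)-enol acetate may isomerise to the (E)-isomer by reversible acetate addition, or the terminal alkyne may react with palladium in other ways.

   Fallback (enolate O-acylation in place of alkyne addition): it sets out from 4 and returns at 7. 4 is N-acetylated (n-BuLi, AcCl) to 3-acetyl-1,3-oxazolidin-2-one F6. Its lithium enolate (LiN(SiMe3)2) is formylated with ethyl formate to the lithium chelate of 3-[(2Z)-3-hydroxyprop-2-enoyl]-1,3-oxazolidin-2-one F7. O-Acetylation of this chelate with AcCl in toluene at −78 °C gives 7, by analogy with the (Z)-selective O-sulfonylation and O-phosphorylation of chelated β-dicarbonyl enolates.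

4. Step 6. Under basic fluoride the free C8 alkoxide may undergo retro-aldol cleavage and re-closure with loss of the C7/C8 relation, or the bridged ketone may open incompletely.

   Fallback (Lewis acid opening after silylation, with no free alkoxide): it sets out from 9 and returns at 12. 9 is silylated at both hydroxyls (Et3SiOTf 2.2 equiv, 2,6-lutidine, −78 °C) to the bis(triethylsilyl) ether F8. More Et3SiOTf at 0–23 °C silylates the bridge oxygen, the silyl enol ether pushes the C4a–O bond open (the silyl triflate opening known for 7-oxanorbornan-2-ones through their silyl enol ethers), and loss of iPr3SiOTf leaves 12 directly.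

5. Step 18. The tertiary silyl ether at C7 may need conditions under which fluoride or acid opens the activated epoxide.

   Fallback (a different protecting-group plan, leaving C7–OH free): it sets out from 11 and returns at 26. 11 is silylated only at the primary and secondary hydroxyls (Et3SiCl, imidazole) to (4S,5R,6S)-6-hydroxy-3,6-dimethyl-5-(triethylsilyloxy)-4-[(triethylsilyloxy)methyl]cyclohex-2-en-1-one F9. Swern oxidation as in step 8 gives (4Z,5R,6S)-6-hydroxy-4-(hydroxymethylidene)-3,6-dimethyl-5-(triethylsilyloxy)cyclohex-2-en-1-one F10. Acylation with 23 as in step 17, with one more equivalent of LiN(iPr)2, gives the 8,14-bis(triethylsilyl) ether of Pestaphilone D F11. Only two secondary silyl ethers remain, which Et3N·3HF or cold buffered HF·pyridine should remove to give 26.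

**Further compounds**

F1 | step 4 | (4R)-4-benzyl-3-(prop-2-ynoyl)-1,3-oxazolidin-2-one | C#CC(=O)N1[C@H](Cc2ccccc2)COC1=O
F2 | step 4 | (4R)-3-[(2Z)-3-acetoxyprop-2-enoyl]-4-benzyl-1,3-oxazolidin-2-one | CC(=O)O/C=C\C(=O)N1[C@H](Cc2ccccc2)COC1=O
F3 | step 4 | (4R)-3-{[(1S,2S,3R,4S)-3-acetoxy-1,4-dimethyl-5-(triisopropylsilyloxy)-7-oxabicyclo[2.2.1]hept-5-en-2-yl]carbonyl}-4-benzyl-1,3-oxazolidin-2-one | C[C@@]12O[C@@](C)(C=C1O[Si](C(C)C)(C(C)C)C(C)C)[C@@H](C(=O)N1[C@H](Cc3ccccc3)COC1=O)[C@H]2OC(C)=O
F4 | step 17 | (2R,3S)-2-methyl-3-[(2E,4R,5S)-4-methyl-5-(triethylsilyloxy)hex-2-en-2-yl]oxirane-2-carbaldehyde | C/C(=C\[C@@H](C)[C@H](C)O[Si](CC)(CC)CC)[C@@H]1O[C@@]1(C)C=O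
F5 | step 17 | (4Z,5R,6S)-3-{2-hydroxy-2-[(2S,3S)-2-methyl-3-[(2E,4R,5S)-4-methyl-5-(triethylsilyloxy)hex-2-en-2-yl]oxiran-2-yl]ethyl}-4-(hydroxymethylidene)-6-methyl-5,6-bis(triethylsilyloxy)cyclohex-2-en-1-one (carbinol epimers) | C/C(=C\[C@@H](C)[C@H](C)O[Si](CC)(CC)CC)[C@@H]1O[C@@]1(C)C(O)CC1=CC(=O)[C@@](C)(O[Si](CC)(CC)CC)[C@H](O[Si](CC)(CC)CC)/C1=C\O
F6 | step 3 | 3-acetyl-1,3-oxazolidin-2-one | CC(=O)N1CCOC1=O
F7 | step 3 | 3-[(2Z)-3-hydroxyprop-2-enoyl]-1,3-oxazolidin-2-one (as its lithium chelate) | O/C=C\C(=O)N1CCOC1=O
F8 | step 6 | triethyl{[(1S,2R,3S,4R)-1,4-dimethyl-3-[(triethylsilyloxy)methyl]-6-(triisopropylsilyloxy)-7-oxabicyclo[2.2.1]hept-5-en-2-yl]oxy}silane | C[C@@]12O[C@@](C)(C=C1O[Si](C(C)C)(C(C)C)C(C)C)[C@@H](CO[Si](CC)(CC)CC)[C@H]2O[Si](CC)(CC)CC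
F9 | step 18 | (4S,5R,6S)-6-hydroxy-3,6-dimethyl-5-(triethylsilyloxy)-4-[(triethylsilyloxy)methyl]cyclohex-2-en-1-one | CC1=CC(=O)[C@@](C)(O)[C@H](O[Si](CC)(CC)CC)[C@@H]1CO[Si](CC)(CC)CC
F10 | step 18 | (4Z,5R,6S)-6-hydroxy-4-(hydroxymethylidene)-3,6-dimethyl-5-(triethylsilyloxy)cyclohex-2-en-1-one | CC1=CC(=O)[C@@](C)(O)[C@H](O[Si](CC)(CC)CC)/C1=C\O
F11 | step 18 | (7S,8R)-7-hydroxy-7-methyl-3-[(2R,3S)-2-methyl-3-[(2E,4R,5S)-4-methyl-5-(triethylsilyloxy)hex-2-en-2-yl]oxiran-2-yl]-8-(triethylsilyloxy)-7,8-dihydro-6H-isochromen-6-one | C/C(=C\[C@@H](C)[C@H](C)O[Si](CC)(CC)CC)[C@@H]1O[C@@]1(C)C1=CC2=CC(=O)[C@@](C)(O)[C@H](O[Si](CC)(CC)CC)C2=CO1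
A1 | alternative 1 | methyl (1S,5S,6R)-5-[(tert-butyldimethylsilyl)oxy]-6-hydroxy-2,5-dimethyl-4-oxocyclohex-2-ene-1-carboxylate | COC(=O)[C@H]1C(C)=CC(=O)[C@@](C)(O[Si](C)(C)C(C)(C)C)[C@@H]1O
A2 | alternative 1 | methyl (3Z,6S)-6-[(tert-butyldimethylsilyl)oxy]-3,6-dimethyl-5,7-dioxohept-3-enoate | COC(=O)C/C(C)=C\C(=O)[C@@](C)(O[Si](C)(C)C(C)(C)C)C=O
A3 | alternative 2 | tris(triethylsilyl) ether of Pestaphilone D (identical with 25) | C/C(=C\[C@@H](C)[C@H](C)O[Si](CC)(CC)CC)[C@@H]1O[C@@]1(C)C1=CC2=CC(=O)[C@@](C)(O[Si](CC)(CC)CC)[C@H](O[Si](CC)(CC)CC)C2=CO1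
A4 | alternative 2 | (5R,6S)-4-(hydroxymethylidene)-6-methyl-5,6-bis(triethylsilyloxy)cyclohex-2-en-1-one | C1=CC(=O)[C@@](C)(O[Si](CC)(CC)CC)[C@H](O[Si](CC)(CC)CC)C1=CO
A5 | alternative 2 | (2S,3S)-2-ethynyl-2-methyl-3-[(2E,4R,5S)-4-methyl-5-(triethylsilyloxy)hex-2-en-2-yl]oxirane | C/C(=C\[C@@H](C)[C@H](C)O[Si](CC)(CC)CC)[C@@H]1O[C@@]1(C)C#C
A6 | alternative 3 | (8S,9R)-9-[(tert-butyldimethylsilyl)oxy]-8-hydroxy-8-methyl-1,4-dioxaspiro[4.5]decan-7-one | C1C(=O)[C@@](C)(O)[C@H](O[Si](C)(C)C(C)(C)C)CC12OCCO2
A7 | alternative 3 | 2-{2-[(2R)-2-[(tert-butyldimethylsilyl)oxy]-3-oxobutyl]-1,3-dioxolan-2-yl}acetaldehyde | O=CCC1(OCCO1)C[C@@H](O[Si](C)(C)C(C)(C)C)C(C)=O
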